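The ring is numbered C1 (bearing C7) to C6, with the benzoate on C5 and the free hydroxyl on C6. The route rests on disconnecting C1–C6 and C2–C3: O6 sits on the ring carbon next to the C7-bearing C1, which is the ortho relationship produced when a 1-oxygenated diene (C3–C6) adds to an acetylenic carbonyl (C1, C2, C7). One ligand-controlled, copper-catalysed [4+2] closes the cyclohexadiene ring and sets C6. The isolated C4=C5 double bond that remains then carries oxygen across to C5, trans to O6. The precursors are an (E)-1-silyloxybutadiene and a chelating N-propioloylpyrazole.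

Key step: step 3

Assumption: the route is written for the ligand enantiomer that delivers the (6S) adduct.

Step 1
Reactants: 1 (E)-crotonaldehyde
Product: 2 (E)-1-(tert-butyldimethylsilyloxy)buta-1,3-diene
Conditions: TBSOTf, Et3N, Et2O, 0 °C to rt; distillation
Reagents that add atoms: tert-butyldimethylsilyl trifluoromethanesulfonate, CC(C)(C)[Si](C)(C)OS(=O)(=O)C(F)(F)F
Why: Soft enolisation (vinylogous silyl enol ether formation): the aldehyde oxygen is silylated and triethylamine removes a γ-hydrogen of the oxocarbenium ion, which should favour the E-dienol ether, while any Z isomer is a spectator in step 3 because it reaches the s-cis conformation only with difficulty; no stereocentre is formed.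

Step 2
Reactants: 3 propiolic acid, 4 3,5-dimethylpyrazole
Product: 6 1-(3,5-dimethylpyrazol-1-yl)prop-2-yn-1-one, via O-propioloyl-N,N'-dicyclohexylisourea 5 (not isolated)
Conditions: DCC, CH2Cl2, −20 to 0 °C
Reagents that add atoms: none
Why: Carbodiimide-mediated N-acylation: DCC activates the acid as the O-acylisourea 5, which acylates N1 of the symmetrical pyrazole, and the low temperature suppresses conjugate addition of the pyrazole to the ynoyl unit; no stereocentre is formed.

Step 3
Reactants: 2 (E)-1-(tert-butyldimethylsilyloxy)buta-1,3-diene, 6 1-(3,5-dimethylpyrazol-1-yl)prop-2-yn-1-one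
Product: 7 (S)-[6-(tert-butyldimethylsilyloxy)cyclohexa-1,4-dien-1-yl](3,5-dimethylpyrazol-1-yl)methanone
Conditions: Cu(OTf)2 (10 mol %), the appropriate enantiomer of 2,2'-isopropylidenebis(4-tert-butyl-2-oxazoline) (11 mol %), 4 Å MS, 2 (1.5 equiv), CH2Cl2, −78 to −40 °C; cold filtration through Et3N-deactivated silica
Reagents that add atoms: none
Why: The acyl pyrazole binds the bis(oxazoline) complex of Cu(OTf)2 (divalent copper) as a five-membered chelate through the carbonyl oxygen and pyrazole N2, which lowers the alkyne LUMO and puts its largest coefficient on the terminal carbon (future C2), while the diene HOMO is largest at the terminus remote from oxygen (future C3), so a concerted but asynchronous [4+2] forms C2–C3 slightly ahead of C1–C6. The closest known reaction type is the enantioselective Diels–Alder reaction of 1-propioloylpyrazoles with dienes under chiral divalent-copper Lewis acids, applied here to a diene not yet tried. The cyclohexa-1,4-diene ring is closed by this suprafacial six-electron cycloaddition of the s-cis diene, both ring bonds arising in one event, and because the alkyne carbons stay sp2 only one stereocentre (C6) is created. C6 is controlled by the ligand: a tert-butyl group screens one face of the planar chelate and the diene is expected to turn its silyloxy terminus away from the 5-methyl group of the pyrazole, so that a single diene face is bonded. The step needs ortho regioselectivity, secured by the oxygen donor at the diene terminus and the acceptor on the alkyne, and it needs the adduct to survive, which the robust TBS ether and a cold, neutral work-up should secure by preventing loss of silanol to the arene; a [2+2] addition at the enol ether is the expected minor diversion.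

Step 4
Reactants: 7 (S)-[6-(tert-butyldimethylsilyloxy)cyclohexa-1,4-dien-1-yl](3,5-dimethylpyrazol-1-yl)methanone
Product: 8 [(1R,2R,6R)-2-(tert-butyldimethylsilyloxy)-7-oxabicyclo[4.1.0]hept-3-en-3-yl](3,5-dimethylpyrazol-1-yl)methanone (epoxide across ring C4–C5, anti to the C6 silyloxy group)
Conditions: DMDO (acetone solution), CH2Cl2, −20 to 0 °C
Reagents that add atoms: dimethyldioxirane, CC1(C)OO1
Why: Electrophilic dioxirane epoxidation under neutral conditions should attack the isolated, electron-richer C4=C5 alkene in preference to the acyl-conjugated C1=C2, and the pseudoaxial silyloxy group on C6 blocks its own face so that oxygen is delivered anti to it, which sets C4 and C5 by substrate control.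

Step 5
Reactants: 8 [(1R,2R,6R)-2-(tert-butyldimethylsilyloxy)-7-oxabicyclo[4.1.0]hept-3-en-3-yl](3,5-dimethylpyrazol-1-yl)methanone
Product: 9 [(5R,6R)-6-(tert-butyldimethylsilyloxy)-5-hydroxycyclohexa-1,3-dien-1-yl](3,5-dimethylpyrazol-1-yl)methanone
Conditions: DBU (0.2 equiv), CH2Cl2, −20 to 0 °C; pH 7 phosphate buffer quench
Reagents that add atoms: none
Why: Vinylogous E1cB opening of a γ,δ-epoxy enoyl system: DBU removes a C3 hydrogen, which is γ to the acyl pyrazole and next to the epoxide, and the extended enolate breaks the C4–O bond to give the conjugated C1=C2–C3=C4 diene and the C5 hydroxyl; the C5–O bond is untouched, so its trans relation to O6 from step 4 is kept and no new stereocentre is formed.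

Step 6
Reactants: 9 [(5R,6R)-6-(tert-butyldimethylsilyloxy)-5-hydroxycyclohexa-1,3-dien-1-yl](3,5-dimethylpyrazol-1-yl)methanone
Product: 11 (1R,6R)-6-(tert-butyldimethylsilyloxy)-5-(hydroxymethyl)cyclohexa-2,4-dien-1-ol, via C7 aldehyde 10 (not isolated)
Conditions: NaBH4, THF/H2O (10:1), 0 °C; aq NH4Cl
Reagents that add atoms: none
Why: Hydride reduction of an activated amide: borohydride adds to the acyl pyrazole, loss of the pyrazole gives aldehyde 10, and 1,2-reduction of this dienal gives the allylic alcohol, while the silyl ether and the diene are inert; no stereocentre is formed or touched.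

Step 7
Reactants: 11 (1R,6R)-6-(tert-butyldimethylsilyloxy)-5-(hydroxymethyl)cyclohexa-2,4-dien-1-ol
Product: 12 [(5R,6R)-5-(benzoyloxy)-6-(tert-butyldimethylsilyloxy)cyclohexa-1,3-dien-1-yl]methyl benzoate
Conditions: BzCl (2.5 equiv), pyridine, DMAP (cat.), CH2Cl2, 0 °C to rt
Reagents that add atoms: benzoyl chloride, O=C(Cl)c1ccccc1
Why: DMAP-catalysed acylation with an acid chloride esterifies both free hydroxyls, the primary O7 and the secondary O5, while O6 stays masked as its silyl ether, so the benzoate pattern follows from the order in which the oxygens were unveiled; no stereocentre is touched.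

Step 8
Reactants: 12 [(5R,6R)-5-(benzoyloxy)-6-(tert-butyldimethylsilyloxy)cyclohexa-1,3-dien-1-yl]methyl benzoate
Product: 13 [(5R,6R)-5-(benzoyloxy)-6-hydroxycyclohexa-1,3-dien-1-yl]methyl benzoate
Conditions: HF·pyridine, pyridine, THF, 0 °C to rt
Reagents that add atoms: none
Why: Fluoride-induced Si–O cleavage under buffered, weakly acidic conditions frees O6 without generating its alkoxide, so a 1,2-shift of the neighbouring benzoate from O5 and aromatisation are not expected, and C5 and C6 keep their configuration.

Compound list
1 | (E)-crotonaldehyde | C/C=C/C=O | starting material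
2 | (E)-1-(tert-butyldimethylsilyloxy)buta-1,3-diene | C=C/C=C/O[Si](C)(C)C(C)(C)C | intermediate
3 | propiolic acid | C#CC(=O)O | starting material
4 | 3,5-dimethylpyrazole | Cc1cc(C)n[nH]1 | starting material
5 | O-propioloyl-N,N'-dicyclohexylisourea | C#CC(=O)OC(=NC1CCCCC1)NC1CCCCC1 | intermediate (not isolated)
6 | 1-(3,5-dimethylpyrazol-1-yl)prop-2-yn-1-one | C#CC(=O)n1nc(C)cc1C | intermediate
7 | (S)-[6-(tert-butyldimethylsilyloxy)cyclohexa-1,4-dien-1-yl](3,5-dimethylpyrazol-1-yl)methanone | O=C(C1=CCC=C[C@@H]1O[Si](C)(C)C(C)(C)C)n1nc(C)cc1C | intermediate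
8 | [(1R,2R,6R)-2-(tert-butyldimethylsilyloxy)-7-oxabicyclo[4.1.0]hept-3-en-3-yl](3,5-dimethylpyrazol-1-yl)methanone | O=C(C1=CC[C@H]2O[C@H]2[C@@H]1O[Si](C)(C)C(C)(C)C)n1nc(C)cc1C | intermediate
9 | [(5R,6R)-6-(tert-butyldimethylsilyloxy)-5-hydroxycyclohexa-1,3-dien-1-yl](3,5-dimethylpyrazol-1-yl)methanone | O=C(C1=CC=C[C@@H](O)[C@@H]1O[Si](C)(C)C(C)(C)C)n1nc(C)cc1C | intermediate
10 | (5R,6R)-6-(tert-butyldimethylsilyloxy)-5-hydroxycyclohexa-1,3-diene-1-carbaldehyde | O=CC1=CC=C[C@@H](O)[C@@H]1O[Si](C)(C)C(C)(C)C | intermediate (not isolated)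
11 | (1R,6R)-6-(tert-butyldimethylsilyloxy)-5-(hydroxymethyl)cyclohexa-2,4-dien-1-ol | OCC1=CC=C[C@@H](O)[C@@H]1O[Si](C)(C)C(C)(C)C | intermediate
12 | [(5R,6R)-5-(benzoyloxy)-6-(tert-butyldimethylsilyloxy)cyclohexa-1,3-dien-1-yl]methyl benzoate | O=C(OCC1=CC=C[C@@H](OC(=O)c2ccccc2)[C@@H]1O[Si](C)(C)C(C)(C)C)c1ccccc1 | intermediate
13 | [(5R,6R)-5-(benzoyloxy)-6-hydroxycyclohexa-1,3-dien-1-yl]methyl benzoate | O=C(OCC1=CC=C[C@@H](OC(=O)c2ccccc2)[C@@H]1O)c1ccccc1 | target

Total step count: 8. Longest linear sequence: 7 steps (steps 1, 3, 4, 5, 6, 7, 8).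

Steps most likely to fail

Step 3. The ligand may not discriminate the diene faces well enough, or the Lewis acid may strip the silyl group or trigger loss of silanol, which aromatises the adduct. The fallback sets out from 2 and returns at 11.
- Uncatalysed Diels–Alder reaction of 2 with commercial ethyl propiolate (C#CC(=O)OCC; toluene, 80 °C) should give racemic ethyl 6-(tert-butyldimethylsilyloxy)cyclohexa-1,4-diene-1-carboxylate F1.
- DMDO as in step 4 should give the racemic anti epoxide, ethyl rac-(1R,2R,6R)-2-(tert-butyldimethylsilyloxy)-7-oxabicyclo[4.1.0]hept-3-ene-3-carboxylate F2.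
- Catalytic DBU as in step 5 should give ethyl rac-(5R,6R)-6-(tert-butyldimethylsilyloxy)-5-hydroxycyclohexa-1,3-diene-1-carboxylate F3.
- Lipase-catalysed kinetic resolution (Burkholderia cepacia lipase, vinyl acetate, tert-butyl methyl ether, 30 °C, stopped near half conversion) is expected to acetylate the (5R) enantiomer, following the empirical size rule for secondary alcohols. This would give ethyl (5R,6R)-5-acetoxy-6-(tert-butyldimethylsilyloxy)cyclohexa-1,3-diene-1-carboxylate F4, separated from the unreacted (5S,6S) half of F3.
- i-Bu2AlH (CH2Cl2, −78 °C) then reduces the ester and removes the acetate, giving diol 11.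

Step 5. A second deprotonation at C5 with expulsion of silanolate would aromatise the product, and the activated amide may acylate the liberated C5 hydroxyl of another molecule. The fallback sets out from 7, avoids base and replaces steps 4 and 5, returning at 9.
- Schenck ene reaction of 7 with singlet oxygen (O2, tetraphenylporphyrin, hν, CH2Cl2, −78 °C) should add oxygen at C5 anti to the silyloxy group while a C3 hydrogen is transferred and the alkene moves to C3=C4. This gives [(5R,6R)-6-(tert-butyldimethylsilyloxy)-5-hydroperoxycyclohexa-1,3-dien-1-yl](3,5-dimethylpyrazol-1-yl)methanone F5.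
- Reduction in the same flask with PPh3 gives 9.

Step 6. Hydride may add in conjugate fashion to the dienoyl system, the acyl pyrazole may hydrolyse before it is reduced, and the alkaline medium may cause elimination. The fallback sets out from 9 and returns at 11.
- Methanolysis of the acyl pyrazole (MeOH, DMAP cat., rt) should give methyl (5R,6R)-6-(tert-butyldimethylsilyloxy)-5-hydroxycyclohexa-1,3-diene-1-carboxylate F6.
- 1,2-Selective reduction with i-Bu2AlH (CH2Cl2, −78 °C) gives diol 11.

Further compounds
F1 | step 3 | racemic ethyl 6-(tert-butyldimethylsilyloxy)cyclohexa-1,4-diene-1-carboxylate | CCOC(=O)C1=CCC=CC1O[Si](C)(C)C(C)(C)C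
F2 | step 3 | ethyl rac-(1R,2R,6R)-2-(tert-butyldimethylsilyloxy)-7-oxabicyclo[4.1.0]hept-3-ene-3-carboxylate (racemate, one enantiomer drawn) | CCOC(=O)C1=CC[C@H]2O[C@H]2[C@@H]1O[Si](C)(C)C(C)(C)C
F3 | step 3 | ethyl rac-(5R,6R)-6-(tert-butyldimethylsilyloxy)-5-hydroxycyclohexa-1,3-diene-1-carboxylate (racemate, one enantiomer drawn) | CCOC(=O)C1=CC=C[C@@H](O)[C@@H]1O[Si](C)(C)C(C)(C)C
F4 | step 3 | ethyl (5R,6R)-5-acetoxy-6-(tert-butyldimethylsilyloxy)cyclohexa-1,3-diene-1-carboxylate | CCOC(=O)C1=CC=C[C@@H](OC(C)=O)[C@@H]1O[Si](C)(C)C(C)(C)C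
F5 | step 5 | [(5R,6R)-6-(tert-butyldimethylsilyloxy)-5-hydroperoxycyclohexa-1,3-dien-1-yl](3,5-dimethylpyrazol-1-yl)methanone | O=C(C1=CC=C[C@@H](OO)[C@@H]1O[Si](C)(C)C(C)(C)C)n1nc(C)cc1C
F6 | step 6 | methyl (5R,6R)-6-(tert-butyldimethylsilyloxy)-5-hydroxycyclohexa-1,3-diene-1-carboxylate | COC(=O)C1=CC=C[C@@H](O)[C@@H]1O[Si](C)(C)C(C)(C)C
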